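The C6–C7–C8 bridge of the bicyclo[3.3.1]nonane, with the prenyl group on C7 and the two methyl groups on C8, is a concealed lavandulyl unit, the antipode of the lavandulyl chain on C5. Both antipodes of lavandulol are therefore placed on C5 of a dearomatised 2,4-diformylphloroglucinol, whose ring carbons C1 and C3 are identical, so that C5 is not yet a stereocentre. Ionisation of a tertiary methyl ether in the (R)-lavandulol-derived chain then lets one of the two formyl-bearing enol carbons close the C1–C8 bond; this one operation builds the bicycle and fixes C1 and C5 from C7. Afterwards the C1 formyl group becomes the aroyl group and the C3 formyl group is exchanged for prenyl.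

Key step: step 6

Remark: locants C1–C9 are those of the bicyclic core of 20 (C1 aroyl-bearing bridgehead, C5 lavandulyl-bearing bridgehead, C9 bridging carbonyl) and are used for the monocyclic precursors too; both enantiomers of lavandulol are taken as purchasable in enantiopure form.

Step 1
Reactants: 1 (R)-lavandulol
Product: 3 (2S)-2-(2-methoxypropan-2-yl)-5-methylhex-4-en-1-ol, via alkylmercury acetate 2 (not isolated)
Conditions: Hg(OAc)2 (1.0 equiv), MeOH, 0 °C; then NaBH4, 3 M NaOH, 0 °C
Reagents that add atoms: methanol, CO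
Why: Markovnikov alkoxymercuration–demercuration, in which the unhindered 1,1-disubstituted alkene should be mercurated much faster than the trisubstituted one; the stereocentre is untouched (R becomes S only through the change in priorities).

Step 2
Reactants: 3 (2S)-2-(2-methoxypropan-2-yl)-5-methylhex-4-en-1-ol
Product: 4 (2S)-2-(2-methoxypropan-2-yl)-5-methylhex-4-en-1-yl trifluoromethanesulfonate
Conditions: Tf2O (1.1 equiv), pyridine (1.5 equiv), CH2Cl2, –78 °C; used at once
Reagents that add atoms: trifluoromethanesulfonic anhydride, O=S(=O)(OS(=O)(=O)C(F)(F)F)C(F)(F)F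
Why: O-sulfonylation of the primary alcohol; the tertiary methyl ether and the alkene are inert at this temperature and no stereocentre is involved.

Step 3
Reactants: 5 (S)-lavandulol
Product: 6 (S)-lavandulyl trifluoromethanesulfonate
Conditions: Tf2O (1.1 equiv), pyridine (1.5 equiv), CH2Cl2, –78 °C; used at once
Reagents that add atoms: trifluoromethanesulfonic anhydride, O=S(=O)(OS(=O)(=O)C(F)(F)F)C(F)(F)F
Why: O-sulfonylation of the primary alcohol, which turns the second lavandulol antipode into a primary electrophile without touching its stereocentre.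

Step 4
Reactants: 7 2,4,6-trihydroxybenzene-1,3-dicarbaldehyde and 4 (2S)-2-(2-methoxypropan-2-yl)-5-methylhex-4-en-1-yl trifluoromethanesulfonate
Product: 8 2,4,6-trihydroxy-5-[(2S)-2-(2-methoxypropan-2-yl)-5-methylhex-4-en-1-yl]benzene-1,3-dicarbaldehyde
Conditions: 7 (2 equiv), LiN(SiMe3)2 (3 equiv per 7), THF, 0 °C; then 4, 0 → 23 °C; AcOH quench
Reagents that add atoms: none
Why: C-alkylation of a lithium phloroglucinolate by SN2 displacement of a primary triflate; C5 is the only unsubstituted ring carbon, the lithium counter-ion in THF should favour carbon over oxygen, and excess 7 should suppress double alkylation.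

Step 5
Reactants: 8 2,4,6-trihydroxy-5-[(2S)-2-(2-methoxypropan-2-yl)-5-methylhex-4-en-1-yl]benzene-1,3-dicarbaldehyde and 6 (S)-lavandulyl trifluoromethanesulfonate
Product: 9 4,6-dihydroxy-5-[(2S)-2-(2-methoxypropan-2-yl)-5-methylhex-4-en-1-yl]-5-[(2R)-5-methyl-2-(prop-1-en-2-yl)hex-4-en-1-yl]-2-oxocyclohexa-3,6-diene-1,3-dicarbaldehyde
Conditions: LiN(SiMe3)2 (3 equiv), THF, 0 °C; then 6 (1.5 equiv), 0 → 23 °C; AcOH quench
Reagents that add atoms: none
Why: alkylative dearomatisation of the phloroglucinolate at C5, the only ring carbon without an acyl group; because C1 and C3 both carry formyl, the new quaternary C5 is not a stereocentre and no facial selectivity is needed.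

Step 6
Reactants: 9 4,6-dihydroxy-5-[(2S)-2-(2-methoxypropan-2-yl)-5-methylhex-4-en-1-yl]-5-[(2R)-5-methyl-2-(prop-1-en-2-yl)hex-4-en-1-yl]-2-oxocyclohexa-3,6-diene-1,3-dicarbaldehyde
Product: 12 (1S,5R,7S)-2-hydroxy-8,8-dimethyl-7-(3-methylbut-2-en-1-yl)-5-[(2R)-5-methyl-2-(prop-1-en-2-yl)hex-4-en-1-yl]-4,9-dioxobicyclo[3.3.1]non-2-ene-1,3-dicarbaldehyde, via bis-silyl enol ether 10 (not isolated), via silylated bicycle 11 (not isolated)
Conditions: Me3SiOTf (3 equiv), 2,6-lutidine (4 equiv), CH2Cl2, –78 → 0 °C; then aq. NaHCO3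
Reagents that add atoms: none
Why: Me3SiOTf should first turn both enol hydroxyl groups into silyl enol ethers (10) and then ionise the tertiary methyl ether to the C8 carbocation, which the enol carbon C1 captures in an SN1 alkylation; loss of the silyl group gives 11 and work-up gives 12. The closest known reaction types are the Lewis acid-mediated tert-alkylation of silyl enol ethers by tertiary carbocations (Reetz alkylation) and the biomimetic cationic cyclisation of dearomatised acylphloroglucinols. The cyclohexanone ring C1–C9–C5–C6–C7–C8 closes in a 6-(enolendo)-exo mode. C1 and C5 become stereocentres here and are controlled by C7: the chair transition state with the C7 prenyl group equatorial uses the one of the two constitutionally identical enol carbons flanking C5 that leads to the 7-exo bicycle, whereas attack by the other would force the prenyl group axial under the C2–C3–C4 bridge. The step needs closure on carbon instead of oxygen and no protonation of the three other alkenes: closure on oxygen gives a tertiary alkyl enol ether that the same Lewis acid should re-ionise, so the irreversible carbon–carbon closure is the sink, and the lutidine-buffered aprotic medium should leave the prenyl and isopropenyl groups alone.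

Step 7
Reactants: 13 4-bromobenzene-1,2-diol
Product: 14 4-bromo-1,2-bis(tert-butyldimethylsilyloxy)benzene
Conditions: t-BuMe2SiCl (2.4 equiv), imidazole (5 equiv), DMF, 23 °C
Reagents that add atoms: tert-butyldimethylsilyl chloride, CC(C)(C)[Si](C)(C)Cl
Why: O-silylation of both phenols, giving a catechol mask that tolerates aryllithium chemistry and is removed by fluoride at the end.

Step 8
Reactants: 12 (1S,5R,7S)-2-hydroxy-8,8-dimethyl-7-(3-methylbut-2-en-1-yl)-5-[(2R)-5-methyl-2-(prop-1-en-2-yl)hex-4-en-1-yl]-4,9-dioxobicyclo[3.3.1]non-2-ene-1,3-dicarbaldehyde and 14 4-bromo-1,2-bis(tert-butyldimethylsilyloxy)benzene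
Product: 16 bicyclic carbinol with a [3,4-bis(tert-butyldimethylsilyloxy)phenyl](hydroxy)methyl group on C1 (mixture of carbinol epimers), via aryllithium 15 (not isolated)
Conditions: 14 (2.3 equiv), n-BuLi (2.2 equiv), THF, –78 °C; then 12, –78 → –40 °C; AcOH quench
Reagents that add atoms: none
Why: bromine–lithium exchange followed by 1,2-addition of the aryllithium to the C1 aldehyde, the only free aldehyde, since the first equivalent deprotonates the C3 formyl-dione to an unreactive anion and the C9 ketone lies between two quaternary carbons; the carbinol centre is not controlled and is removed in step 9.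

Step 9
Reactants: 16 bicyclic carbinol
Product: 17 (1S,5R,7S)-1-[3,4-bis(tert-butyldimethylsilyloxy)benzoyl]-2-hydroxy-8,8-dimethyl-7-(3-methylbut-2-en-1-yl)-5-[(2R)-5-methyl-2-(prop-1-en-2-yl)hex-4-en-1-yl]-4,9-dioxobicyclo[3.3.1]non-2-ene-3-carbaldehyde
Conditions: Dess–Martin periodinane (1.5 equiv), CH2Cl2, 0 → 23 °C
Reagents that add atoms: none
Why: Dess–Martin oxidation of the benzylic carbinol to the aryl ketone; C3 still carries its formyl group and so cannot be oxidised at carbon.

Step 10
Reactants: 17 C1-aroyl C3-formyl bicycle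
Product: 18 (1S,5R,7S)-1-[3,4-bis(tert-butyldimethylsilyloxy)benzoyl]-2-hydroxy-8,8-dimethyl-7-(3-methylbut-2-en-1-yl)-5-[(2R)-5-methyl-2-(prop-1-en-2-yl)hex-4-en-1-yl]bicyclo[3.3.1]non-2-ene-4,9-dione
Conditions: AcOH–H2O–THF (3:1:1), 60 °C
Reagents that add atoms: none
Why: hydrolytic retro-Claisen deformylation of a 2-formyl-1,3-dione, in which water adds to the formyl carbon and the stabilised dione enol leaves; the hindered C1 aroyl group, the aryl silyl ethers and the alkenes should survive aqueous acetic acid.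

Step 11
Reactants: 18 C3-unsubstituted bicyclic dione
Product: 19 (1S,5R,7S)-1-[3,4-bis(tert-butyldimethylsilyloxy)benzoyl]-2-hydroxy-8,8-dimethyl-3,7-bis(3-methylbut-2-en-1-yl)-5-[(2R)-5-methyl-2-(prop-1-en-2-yl)hex-4-en-1-yl]bicyclo[3.3.1]non-2-ene-4,9-dione
Conditions: 3-methylbut-2-enal (1.5 equiv), Hantzsch ester (1.2 equiv), L-proline (20 mol %), CH2Cl2, 23 °C
Reagents that add atoms: 3-methylbut-2-enal, CC(C)=CC=O
Why: three-component reductive alkylation of a cyclic 1,3-dione (Knoevenagel condensation, then conjugate hydride transfer from the Hantzsch ester to the exocyclic carbon), which gives the C-prenyl group without O-alkylation or double alkylation.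

Step 12
Reactants: 19 bis-silyl ether of the target
Product: 20 (1S,5R,7S)-1-(3,4-dihydroxybenzoyl)-2-hydroxy-8,8-dimethyl-3,7-bis(3-methylbut-2-en-1-yl)-5-[(2R)-5-methyl-2-(prop-1-en-2-yl)hex-4-en-1-yl]bicyclo[3.3.1]non-2-ene-4,9-dione
Conditions: Bu4NF (2.5 equiv), AcOH (2.5 equiv), THF, 0 °C
Reagents that add atoms: none
Why: fluoride-mediated cleavage of the two aryl silyl ethers under buffered conditions, which should spare the enolised trione, the prenyl groups and the isopropenyl group.

Compound list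
1 | (R)-lavandulol, (2R)-5-methyl-2-(prop-1-en-2-yl)hex-4-en-1-ol | OC[C@H](CC=C(C)C)C(C)=C | starting material
2 | acetoxy[(3S)-3-(hydroxymethyl)-2-methoxy-2,6-dimethylhept-5-en-1-yl]mercury, RHgOAc (C2 not defined) | OC[C@H](CC=C(C)C)C(C)(OC)C[Hg]OC(C)=O | intermediate
3 | (2S)-2-(2-methoxypropan-2-yl)-5-methylhex-4-en-1-ol | OC[C@H](CC=C(C)C)C(C)(C)OC | intermediate
4 | (2S)-2-(2-methoxypropan-2-yl)-5-methylhex-4-en-1-yl trifluoromethanesulfonate | O=S(=O)(OC[C@H](CC=C(C)C)C(C)(C)OC)C(F)(F)F | intermediate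
5 | (S)-lavandulol, (2S)-5-methyl-2-(prop-1-en-2-yl)hex-4-en-1-ol | OC[C@@H](CC=C(C)C)C(C)=C | starting material
6 | (S)-lavandulyl trifluoromethanesulfonate, (2S)-5-methyl-2-(prop-1-en-2-yl)hex-4-en-1-yl trifluoromethanesulfonate | O=S(=O)(OC[C@@H](CC=C(C)C)C(C)=C)C(F)(F)F | intermediate
7 | 2,4,6-trihydroxybenzene-1,3-dicarbaldehyde (2,4-diformylphloroglucinol) | O=Cc1c(O)cc(O)c(C=O)c1O | starting material
8 | 2,4,6-trihydroxy-5-[(2S)-2-(2-methoxypropan-2-yl)-5-methylhex-4-en-1-yl]benzene-1,3-dicarbaldehyde | O=Cc1c(O)c(C[C@H](CC=C(C)C)C(C)(C)OC)c(O)c(C=O)c1O | intermediate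
9 | 4,6-dihydroxy-5-[(2S)-2-(2-methoxypropan-2-yl)-5-methylhex-4-en-1-yl]-5-[(2R)-5-methyl-2-(prop-1-en-2-yl)hex-4-en-1-yl]-2-oxocyclohexa-3,6-diene-1,3-dicarbaldehyde (dearomatised diformylphloroglucinol, both chains on C5) | O=CC1=C(O)C(C[C@H](CC=C(C)C)C(C)(C)OC)(C[C@@H](CC=C(C)C)C(C)=C)C(O)=C(C=O)C1=O | intermediate
10 | 4,6-bis(trimethylsilyl) ether of 9 (bis-silyl enol ether) | O=CC1=C(O[Si](C)(C)C)C(C[C@H](CC=C(C)C)C(C)(C)OC)(C[C@@H](CC=C(C)C)C(C)=C)C(O[Si](C)(C)C)=C(C=O)C1=O | intermediate
11 | trimethylsilyl enol ether of 12 (silyl group on the C4 oxygen, same configuration as 12) | C=C(C)[C@H](CC=C(C)C)C[C@]12C[C@H](CC=C(C)C)C(C)(C)[C@](C=O)(C1=O)C(=O)C(C=O)=C2O[Si](C)(C)C | intermediate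
12 | (1S,5R,7S)-2-hydroxy-8,8-dimethyl-7-(3-methylbut-2-en-1-yl)-5-[(2R)-5-methyl-2-(prop-1-en-2-yl)hex-4-en-1-yl]-4,9-dioxobicyclo[3.3.1]non-2-ene-1,3-dicarbaldehyde (7-exo prenyl) | C=C(C)[C@H](CC=C(C)C)C[C@]12C[C@H](CC=C(C)C)C(C)(C)[C@](C=O)(C1=O)C(O)=C(C=O)C2=O | intermediate
13 | 4-bromobenzene-1,2-diol | Oc1ccc(Br)cc1O | starting material
14 | 4-bromo-1,2-bis(tert-butyldimethylsilyloxy)benzene | CC(C)(C)[Si](C)(C)Oc1ccc(Br)cc1O[Si](C)(C)C(C)(C)C | intermediate
15 | [3,4-bis(tert-butyldimethylsilyloxy)phenyl]lithium | [Li]c1ccc(O[Si](C)(C)C(C)(C)C)c(O[Si](C)(C)C(C)(C)C)c1 | intermediate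
16 | 1-{[3,4-bis(tert-butyldimethylsilyloxy)phenyl](hydroxy)methyl}-2-hydroxy-8,8-dimethyl-7-(3-methylbut-2-en-1-yl)-5-[(2R)-5-methyl-2-(prop-1-en-2-yl)hex-4-en-1-yl]-4,9-dioxobicyclo[3.3.1]non-2-ene-3-carbaldehyde; core arranged in space as in 12 (descriptors 1R,5S,7S by priority change), carbinol centre not defined | C=C(C)[C@H](CC=C(C)C)C[C@]12C[C@H](CC=C(C)C)C(C)(C)[C@](C(O)c3ccc(O[Si](C)(C)C(C)(C)C)c(O[Si](C)(C)C(C)(C)C)c3)(C1=O)C(O)=C(C=O)C2=O | intermediate
17 | (1S,5R,7S)-1-[3,4-bis(tert-butyldimethylsilyloxy)benzoyl]-2-hydroxy-8,8-dimethyl-7-(3-methylbut-2-en-1-yl)-5-[(2R)-5-methyl-2-(prop-1-en-2-yl)hex-4-en-1-yl]-4,9-dioxobicyclo[3.3.1]non-2-ene-3-carbaldehyde | C=C(C)[C@H](CC=C(C)C)C[C@]12C[C@H](CC=C(C)C)C(C)(C)[C@](C(=O)c3ccc(O[Si](C)(C)C(C)(C)C)c(O[Si](C)(C)C(C)(C)C)c3)(C1=O)C(O)=C(C=O)C2=O | intermediate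
18 | (1S,5R,7S)-1-[3,4-bis(tert-butyldimethylsilyloxy)benzoyl]-2-hydroxy-8,8-dimethyl-7-(3-methylbut-2-en-1-yl)-5-[(2R)-5-methyl-2-(prop-1-en-2-yl)hex-4-en-1-yl]bicyclo[3.3.1]non-2-ene-4,9-dione | C=C(C)[C@H](CC=C(C)C)C[C@]12C[C@H](CC=C(C)C)C(C)(C)[C@](C(=O)c3ccc(O[Si](C)(C)C(C)(C)C)c(O[Si](C)(C)C(C)(C)C)c3)(C1=O)C(O)=CC2=O | intermediate
19 | (1S,5R,7S)-1-[3,4-bis(tert-butyldimethylsilyloxy)benzoyl]-2-hydroxy-8,8-dimethyl-3,7-bis(3-methylbut-2-en-1-yl)-5-[(2R)-5-methyl-2-(prop-1-en-2-yl)hex-4-en-1-yl]bicyclo[3.3.1]non-2-ene-4,9-dione | C=C(C)[C@H](CC=C(C)C)C[C@]12C[C@H](CC=C(C)C)C(C)(C)[C@](C(=O)c3ccc(O[Si](C)(C)C(C)(C)C)c(O[Si](C)(C)C(C)(C)C)c3)(C1=O)C(O)=C(CC=C(C)C)C2=O | intermediate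
20 | (1S,5R,7S)-1-(3,4-dihydroxybenzoyl)-2-hydroxy-8,8-dimethyl-3,7-bis(3-methylbut-2-en-1-yl)-5-[(2R)-5-methyl-2-(prop-1-en-2-yl)hex-4-en-1-yl]bicyclo[3.3.1]non-2-ene-4,9-dione (CNP0425478.2) | C=C(C)[C@H](CC=C(C)C)C[C@]12C[C@H](CC=C(C)C)C(C)(C)[C@](C(=O)c3ccc(O)c(O)c3)(C1=O)C(O)=C(CC=C(C)C)C2=O | target

Total step count: 12
Longest linear sequence: 10 steps (steps 1, 2, 4, 5, 6, 8, 9, 10, 11, 12)

Steps most likely to fail

Step 6. The carbocation may close on an enol oxygen or lose a proton faster than it forms the bond between two fully substituted carbons. The fallback sets out from 9 and makes closure on oxygen the deliberate first event: BF3·OEt2 in CH2Cl2 at –40 °C should give the cyclic enol ether F1 (a 2,2-dimethyl-3-prenyl-dihydropyran fused across O–C4–C5; both C5 epimers, which converge). F1 is then equilibrated in formic acid at 23 °C, where the tertiary alkyl–oxygen bond ionises reversibly and the carbon–carbon closure is the thermodynamic sink (1,3 oxygen-to-carbon alkyl shift under the same control by C7). The route is rejoined at 12.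

Step 5. The congested ring carbon may be alkylated so slowly that alkylation on oxygen takes over. The fallback sets out from 8: catalytic Me3SiOTf in CH2Cl2 at –20 °C should close the tertiary ether onto the flanking phenol to give the chroman F2, which ties the first chain back and uncovers C5. Alkylation of F2 with 6 (LiN(SiMe3)2, THF) at the ring-fusion carbon then gives the cyclic enol ether F1, which is rearranged in formic acid as above. The route is rejoined at 12.

Step 10. Hydrolytic loss of the formyl group from the stabilised enol may be slow and compete with retro-Claisen cleavage at C1. The fallback sets out from 17 and keeps the formyl carbon as the first carbon of the prenyl group: pyrrolidine (EtOH, 23 °C) should convert the hydroxymethylene group into the enaminone F3, and Me2C=CHMgBr in THF should add to the enamine carbon and expel pyrrolidine (Benary reaction) to give the alkylidene-dione F4. Conjugate reduction of F4 with Hantzsch ester then delivers the C3 prenyl group. The route is rejoined at 19.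

Further compounds
F1 | step 6 | cyclic enol ether: dearomatised diformyl ring with the (S)-lavandulol-derived chain on C5 and a (3S)-2,2-dimethyl-3-(3-methylbut-2-en-1-yl)dihydropyran fused across O–C4–C5 (C5 not defined) | O=CC1=C(O)C2(C[C@@H](CC=C(C)C)C(C)=C)C[C@H](CC=C(C)C)C(C)(C)OC2=C(C=O)C1=O
F2 | step 5 | (3S)-5,7-dihydroxy-2,2-dimethyl-3-(3-methylbut-2-en-1-yl)chromane-6,8-dicarbaldehyde | O=Cc1c(O)c2C[C@H](CC=C(C)C)C(C)(C)Oc2c(C=O)c1O
F3 | step 10 | pyrrolidine enaminone of 17 (3-(pyrrolidin-1-ylmethylidene)-2,4,9-trione, core as in 17, alkene geometry not defined) | C=C(C)[C@H](CC=C(C)C)C[C@]12C[C@H](CC=C(C)C)C(C)(C)[C@](C(=O)c3ccc(O[Si](C)(C)C(C)(C)C)c(O[Si](C)(C)C(C)(C)C)c3)(C1=O)C(=O)C(=CN4CCCC4)C2=O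
F4 | step 10 | 3-(3-methylbut-2-en-1-ylidene)-2,4,9-trione (core and silyl ethers as in 17, alkene geometry not defined) | C=C(C)[C@H](CC=C(C)C)C[C@]12C[C@H](CC=C(C)C)C(C)(C)[C@](C(=O)c3ccc(O[Si](C)(C)C(C)(C)C)c(O[Si](C)(C)C(C)(C)C)c3)(C1=O)C(=O)C(=CC=C(C)C)C2=O
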